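**Retrosynthetic overview**

- The target is reached from its hepta-MOM ether. The chalcone enone is made late by Claisen–Schmidt condensation, and the prenylated benzoyl group by aryllithium addition to a ring aldehyde followed by oxidation.
- The cyclohexene core (numbered C1 = carbonyl-bearing carbon, C2 = resorcinol-bearing carbon, C3=C4(Me), C5H2, C6 = 4-oxyphenyl-bearing carbon) comes from ring-closing metathesis at C3=C4 of an acyclic vinyl/methallyl diene aldehyde that already holds all three stereocentres.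
- The diene aldehyde comes from an iridium/amine dual-catalytic α-allylation (C1–C2 bond, C1 and C2 set by the two catalysts) of a racemic aryl vinyl carbinol with an (S)-β-aryl aldehyde.
- The (S)-aldehyde comes from rhodium/(R)-BINAP conjugate arylation of 5,6-dihydro-2H-pyran-2-one (sets C6). The bromoaryl vinyl carbinol comes from resorcinol (ortho-lithiation/formylation, bromination, vinyl Grignard addition), and the prenyl arene from 4-bromoresorcinol (ortho-lithiation/prenylation).
- Ring order: the four benzene rings are bought; the cyclohexene is the only ring formed, by the metathesis.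

Assumption: the (R)-configured BINOL-derived phosphoramidite–olefin ligand is taken to give the S benzylic centre (C2) from aryl vinyl carbinols; if the first run shows the opposite sense, the (S)-ligand is used and nothing else changes.

**Route**

Step 1
Reactants: 1 resorcinol
Product: 2 1,3-bis(methoxymethoxy)benzene
Conditions: NaH, MOMCl, DMF, 0 °C → rt
Reagents that add atoms: chloromethyl methyl ether (COCCl)
Why: Williamson-type O-alkylation of the bis-phenoxide gives the bis-MOM ether, whose acetal oxygens direct the next lithiation and survive every basic and organometallic step.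

Step 2
Reactants: 2 1,3-bis(methoxymethoxy)benzene
Product: 4 2,6-bis(methoxymethoxy)benzaldehyde, via aryllithium 3 (not isolated)
Conditions: n-BuLi, THF, 0 °C → rt, 1 h; then DMF, 0 °C → rt
Reagents that add atoms: N,N-dimethylformamide (CN(C)C=O)
Why: Directed ortho-metalation removes the C–H flanked by the two MOM ethers, and DMF formylates the aryllithium.

Step 3
Reactants: 4 2,6-bis(methoxymethoxy)benzaldehyde
Product: 5 3-bromo-2,6-bis(methoxymethoxy)benzaldehyde
Conditions: NBS (1.0 equiv), MeCN, 0 °C → rt, dark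
Reagents that add atoms: N-bromosuccinimide (O=C1CCC(=O)N1Br)
Why: Electrophilic aromatic bromination goes to the position ortho to one MOM ether, para to the other and meta to the aldehyde (positions 3 and 5 are equivalent), and the acid-free conditions leave the MOM ethers intact.

Step 4
Reactants: 5 3-bromo-2,6-bis(methoxymethoxy)benzaldehyde
Product: 6 rac-1-[3-bromo-2,6-bis(methoxymethoxy)phenyl]prop-2-en-1-ol
Conditions: CH2=CHMgBr, THF, −78 → 0 °C
Reagents that add atoms: vinylmagnesium bromide (C=C[Mg]Br)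
Why: Grignard 1,2-addition gives the racemic aryl vinyl carbinol, whose configuration does not matter because it is erased in the later allyl-iridium intermediate.

Step 5
Reactants: 7 5,6-dihydro-2H-pyran-2-one; 8 4-(methoxymethoxy)phenylboronic acid
Product: 9 (4R)-4-[4-(methoxymethoxy)phenyl]oxan-2-one
Conditions: [Rh(OH)((R)-BINAP)]2 (1.5 mol%), dioxane/H2O 10:1, 40 °C
Reagents that add atoms: none
Why: Hayashi–Miyaura asymmetric 1,4-addition; (R)-BINAP delivers the aryl group to the face that gives the R lactone (same sense as (R)-3-arylcyclohexanones), which fixes the future C6.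

Step 6
Reactants: 9 (4R)-4-[4-(methoxymethoxy)phenyl]oxan-2-one
Product: 11 (3S)-3-[4-(methoxymethoxy)phenyl]-5-methylhex-5-en-1-ol, via hydroxy ketone 10 (not isolated)
Conditions: MeLi (1.05 equiv), THF, −78 °C; then transfer into the ylide from Ph3PCH3Br and KOt-Bu (3 equiv each), THF, 0 → 45 °C
Reagents that add atoms: methyllithium (C[Li]); methyltriphenylphosphonium bromide (C[P+](c1ccccc1)(c1ccccc1)c1ccccc1.[Br-])
Why: Single addition of MeLi to the lactone gives a lactolate that opens to the keto alkoxide, and Wittig methylenation with the ylide made in the flask converts it to the methallyl group without touching the stereocentre (the descriptor changes only through CIP priorities).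

Step 7
Reactants: 11 (3S)-3-[4-(methoxymethoxy)phenyl]-5-methylhex-5-en-1-ol
Product: 12 (3S)-3-[4-(methoxymethoxy)phenyl]-5-methylhex-5-enal
Conditions: Dess–Martin periodinane, NaHCO3, CH2Cl2, 0 °C → rt
Reagents that add atoms: none
Why: Dess–Martin oxidation stops at the aldehyde under buffered conditions, and the stereocentre is β to the carbonyl so it cannot epimerise.

Step 8
Reactants: 6 rac-1-[3-bromo-2,6-bis(methoxymethoxy)phenyl]prop-2-en-1-ol; 12 (3S)-3-[4-(methoxymethoxy)phenyl]-5-methylhex-5-enal (1.5 equiv, excess recovered)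
Product: 13 (2R,3S)-3-[3-bromo-2,6-bis(methoxymethoxy)phenyl]-2-{(1S)-1-[4-(methoxymethoxy)phenyl]-3-methylbut-3-en-1-yl}pent-4-enal
Conditions: [Ir(cod)Cl]2 (3 mol%), (R)-BINOL-derived phosphoramidite–olefin ligand of 5H-dibenzo[b,f]azepine (12 mol%), (S)-α,α-bis[3,5-bis(trifluoromethyl)phenyl]prolinol trimethylsilyl ether (15 mol%), (MeO)2P(O)OH (cat.), ClCH2CH2Cl, 25 °C
Reagents that add atoms: none
Why: Stereodivergent iridium/amine dual-catalytic α-allylation: the (S)-amine shields one enamine face and sets C1 (R), the ligand on the branched allyl-iridium sets C2 (S), as precedented for a 2,6-dimethoxyaryl vinyl carbinol with 5-methylhex-5-enal.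

Step 9
Reactants: 13 (2R,3S)-3-[3-bromo-2,6-bis(methoxymethoxy)phenyl]-2-{(1S)-1-[4-(methoxymethoxy)phenyl]-3-methylbut-3-en-1-yl}pent-4-enal
Product: 14 (1R,2S,6S)-2-[3-bromo-2,6-bis(methoxymethoxy)phenyl]-6-[4-(methoxymethoxy)phenyl]-4-methylcyclohex-3-ene-1-carbaldehyde
Conditions: second-generation Grubbs catalyst RuCl2(=CHPh)(PCy3)(H2IMes) (5 mol%), CH2Cl2, 40 °C
Reagents that add atoms: none
Why: Ring-closing metathesis of the vinyl and methallyl groups closes the trisubstituted cyclohexene with loss of ethene, under neutral conditions that leave the three stereocentres and the aldehyde untouched.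

Step 10
Reactants: 15 4-bromoresorcinol
Product: 16 1-bromo-2,4-bis(methoxymethoxy)benzene
Conditions: NaH, MOMCl, DMF, 0 °C → rt
Reagents that add atoms: chloromethyl methyl ether (COCCl)
Why: Williamson-type O-alkylation of the bis-phenoxide gives the bis-MOM ether that directs the next lithiation.

Step 11
Reactants: 16 1-bromo-2,4-bis(methoxymethoxy)benzene; 17 prenyl bromide (1-bromo-3-methylbut-2-ene)
Product: 19 1-bromo-2,4-bis(methoxymethoxy)-3-(3-methylbut-2-en-1-yl)benzene, via aryllithium 18 (not isolated)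
Conditions: lithium 2,2,6,6-tetramethylpiperidide (LiTMP), THF, −78 °C; then CuBr·SMe2 (10 mol%), prenyl bromide, −78 → 0 °C
Reagents that add atoms: none
Why: Directed ortho-metalation with an amide base removes the C–H between the two MOM ethers without touching the C–Br bond, and copper-catalysed SN2 allylation places the prenyl group there while keeping the bromide for the next exchange.

Step 12
Reactants: 14 (1R,2S,6S)-2-[3-bromo-2,6-bis(methoxymethoxy)phenyl]-6-[4-(methoxymethoxy)phenyl]-4-methylcyclohex-3-ene-1-carbaldehyde; 19 1-bromo-2,4-bis(methoxymethoxy)-3-(3-methylbut-2-en-1-yl)benzene (1.6 equiv)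
Product: 21 {(1R,2S,6S)-2-[3-bromo-2,6-bis(methoxymethoxy)phenyl]-6-[4-(methoxymethoxy)phenyl]-4-methylcyclohex-3-en-1-yl}[2,4-bis(methoxymethoxy)-3-(3-methylbut-2-en-1-yl)phenyl]methanol (both carbinol epimers), via aryllithium 20 (not isolated)
Conditions: n-BuLi (1.5 equiv), THF, −78 °C, 15 min; then 14, −78 °C, 1 h
Reagents that add atoms: none
Why: Bromine–lithium exchange followed by 1,2-addition to the aldehyde at −78 °C outruns both enolisation at C1 and exchange with the hindered ring bromide; the new carbinol centre is unimportant because it is oxidised in step 16.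

Step 13
Reactants: 21 {(1R,2S,6S)-2-[3-bromo-2,6-bis(methoxymethoxy)phenyl]-6-[4-(methoxymethoxy)phenyl]-4-methylcyclohex-3-en-1-yl}[2,4-bis(methoxymethoxy)-3-(3-methylbut-2-en-1-yl)phenyl]methanol
Product: 23 {(1R,2S,6S)-2-[3-acetyl-2,6-bis(methoxymethoxy)phenyl]-6-[4-(methoxymethoxy)phenyl]-4-methylcyclohex-3-en-1-yl}[2,4-bis(methoxymethoxy)-3-(3-methylbut-2-en-1-yl)phenyl]methanol, via enol ether 22 (not isolated)
Conditions: Bu3Sn(C(OEt)=CH2), Pd(PPh3)4 (5 mol%), toluene, 100 °C; then 1 M aq. HCl, THF, 0 °C, 15 min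
Reagents that add atoms: tributyl(1-ethoxyvinyl)stannane (CCCC[Sn](CCCC)(CCCC)C(=C)OCC); water (O)
Why: Stille coupling installs a masked acetyl group on the aryl bromide, and the electron-rich α-aryl enol ether hydrolyses in cold dilute acid far faster than the aryl MOM ethers.

Step 14
Reactants: 24 2,4-dihydroxybenzaldehyde
Product: 25 2,4-bis(methoxymethoxy)benzaldehyde
Conditions: NaH, MOMCl, DMF, 0 °C → rt
Reagents that add atoms: chloromethyl methyl ether (COCCl)
Why: O-alkylation of the bis-phenoxide, with NaH strong enough to break the hydrogen bond of the 2-hydroxyl to the aldehyde.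

Step 15
Reactants: 23 {(1R,2S,6S)-2-[3-acetyl-2,6-bis(methoxymethoxy)phenyl]-6-[4-(methoxymethoxy)phenyl]-4-methylcyclohex-3-en-1-yl}[2,4-bis(methoxymethoxy)-3-(3-methylbut-2-en-1-yl)phenyl]methanol; 25 2,4-bis(methoxymethoxy)benzaldehyde
Product: 26 (2E)-3-[2,4-bis(methoxymethoxy)phenyl]-1-{3-[(1S,5S,6R)-6-{[2,4-bis(methoxymethoxy)-3-(3-methylbut-2-en-1-yl)phenyl](hydroxy)methyl}-5-[4-(methoxymethoxy)phenyl]-3-methylcyclohex-2-en-1-yl]-2,4-bis(methoxymethoxy)phenyl}prop-2-en-1-one
Conditions: KOH, EtOH/H2O, rt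
Reagents that add atoms: none
Why: Claisen–Schmidt aldol condensation of the methyl ketone gives the (E)-enone by E1cB dehydration, and C1 cannot epimerise in base because its neighbour is still a carbinol.

Step 16
Reactants: 26 the chalcone carbinol of step 15
Product: 27 {(1R,2S,6S)-2-[3-[(2E)-3-[2,4-bis(methoxymethoxy)phenyl]prop-2-enoyl]-2,6-bis(methoxymethoxy)phenyl]-6-[4-(methoxymethoxy)phenyl]-4-methylcyclohex-3-en-1-yl}[2,4-bis(methoxymethoxy)-3-(3-methylbut-2-en-1-yl)phenyl]methanone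
Conditions: Dess–Martin periodinane, NaHCO3, CH2Cl2, 0 °C → rt
Reagents that add atoms: none
Why: Dess–Martin oxidation converges both carbinol epimers on the aryl ketone under buffered, non-enolising conditions, so the cis C1/C2 and trans C1/C6 relationships are kept.

Step 17
Reactants: 27 the hepta-MOM ketone of step 16
Product: 28 {(1R,2S,6S)-2-[3-[(2E)-3-(2,4-dihydroxyphenyl)prop-2-enoyl]-2,6-dihydroxyphenyl]-6-(4-hydroxyphenyl)-4-methylcyclohex-3-en-1-yl}[2,4-dihydroxy-3-(3-methylbut-2-en-1-yl)phenyl]methanone (CNP0218862.2)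
Conditions: 3 M aq. HCl/MeOH 1:4, 25–40 °C, under argon
Reagents that add atoms: none
Why: Acid-catalysed transacetalisation to methanol removes all seven MOM groups in one operation, under conditions used for prenylated 2'-hydroxychalcones and too mild to enolise the hindered C1 ketone.

**Compound list**

1 | resorcinol | Oc1cccc(O)c1 | starting material
2 | 1,3-bis(methoxymethoxy)benzene | COCOc1cccc(OCOC)c1 | intermediate
3 | [2,6-bis(methoxymethoxy)phenyl]lithium (not isolated) | [Li]c1c(OCOC)cccc1OCOC | intermediate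
4 | 2,6-bis(methoxymethoxy)benzaldehyde | O=Cc1c(OCOC)cccc1OCOC | intermediate
5 | 3-bromo-2,6-bis(methoxymethoxy)benzaldehyde | O=Cc1c(OCOC)ccc(Br)c1OCOC | intermediate
6 | rac-1-[3-bromo-2,6-bis(methoxymethoxy)phenyl]prop-2-en-1-ol | C=CC(O)c1c(OCOC)ccc(Br)c1OCOC | intermediate
7 | 5,6-dihydro-2H-pyran-2-one | O=C1C=CCCO1 | starting material
8 | 4-(methoxymethoxy)phenylboronic acid | COCOc1ccc(B(O)O)cc1 | starting material
9 | (4R)-4-[4-(methoxymethoxy)phenyl]oxan-2-one | O=C1C[C@H](c2ccc(OCOC)cc2)CCO1 | intermediate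
10 | (4R)-6-hydroxy-4-[4-(methoxymethoxy)phenyl]hexan-2-one, formed as its lithium alkoxide/lactolate (not isolated) | CC(=O)C[C@@H](CCO)c1ccc(OCOC)cc1 | intermediate
11 | (3S)-3-[4-(methoxymethoxy)phenyl]-5-methylhex-5-en-1-ol | C=C(C)C[C@@H](CCO)c1ccc(OCOC)cc1 | intermediate
12 | (3S)-3-[4-(methoxymethoxy)phenyl]-5-methylhex-5-enal | C=C(C)C[C@@H](CC=O)c1ccc(OCOC)cc1 | intermediate
13 | (2R,3S)-3-[3-bromo-2,6-bis(methoxymethoxy)phenyl]-2-{(1S)-1-[4-(methoxymethoxy)phenyl]-3-methylbut-3-en-1-yl}pent-4-enal | O=C[C@@H]([C@@H](c1c(OCOC)ccc(Br)c1OCOC)C=C)[C@H](CC(C)=C)c1ccc(OCOC)cc1 | intermediate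
14 | (1R,2S,6S)-2-[3-bromo-2,6-bis(methoxymethoxy)phenyl]-6-[4-(methoxymethoxy)phenyl]-4-methylcyclohex-3-ene-1-carbaldehyde | O=C[C@H]1[C@@H](c2c(OCOC)ccc(Br)c2OCOC)C=C(C)C[C@@H]1c1ccc(OCOC)cc1 | intermediate
15 | 4-bromoresorcinol | Oc1ccc(Br)c(O)c1 | starting material
16 | 1-bromo-2,4-bis(methoxymethoxy)benzene | COCOc1ccc(Br)c(OCOC)c1 | intermediate
17 | prenyl bromide (1-bromo-3-methylbut-2-ene) | CC(C)=CCBr | starting material
18 | [3-bromo-2,6-bis(methoxymethoxy)phenyl]lithium (not isolated) | [Li]c1c(OCOC)ccc(Br)c1OCOC | intermediate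
19 | 1-bromo-2,4-bis(methoxymethoxy)-3-(3-methylbut-2-en-1-yl)benzene | CC(C)=CCc1c(OCOC)ccc(Br)c1OCOC | intermediate
20 | [2,4-bis(methoxymethoxy)-3-(3-methylbut-2-en-1-yl)phenyl]lithium (not isolated) | CC(C)=CCc1c(OCOC)ccc([Li])c1OCOC | intermediate
21 | {(1R,2S,6S)-2-[3-bromo-2,6-bis(methoxymethoxy)phenyl]-6-[4-(methoxymethoxy)phenyl]-4-methylcyclohex-3-en-1-yl}[2,4-bis(methoxymethoxy)-3-(3-methylbut-2-en-1-yl)phenyl]methanol, both carbinol epimers | OC(c1ccc(OCOC)c(CC=C(C)C)c1OCOC)[C@H]1[C@@H](c2c(OCOC)ccc(Br)c2OCOC)C=C(C)C[C@@H]1c1ccc(OCOC)cc1 | intermediate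
22 | the 3-(1-ethoxyethenyl) analogue of 21, Br replaced by C(OEt)=CH2 (not isolated) | OC(c1ccc(OCOC)c(CC=C(C)C)c1OCOC)[C@H]1[C@@H](c2c(OCOC)ccc(C(=C)OCC)c2OCOC)C=C(C)C[C@@H]1c1ccc(OCOC)cc1 | intermediate
23 | {(1R,2S,6S)-2-[3-acetyl-2,6-bis(methoxymethoxy)phenyl]-6-[4-(methoxymethoxy)phenyl]-4-methylcyclohex-3-en-1-yl}[2,4-bis(methoxymethoxy)-3-(3-methylbut-2-en-1-yl)phenyl]methanol, both carbinol epimers | OC(c1ccc(OCOC)c(CC=C(C)C)c1OCOC)[C@H]1[C@@H](c2c(OCOC)ccc(C(C)=O)c2OCOC)C=C(C)C[C@@H]1c1ccc(OCOC)cc1 | intermediate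
24 | 2,4-dihydroxybenzaldehyde | O=Cc1ccc(O)cc1O | starting material
25 | 2,4-bis(methoxymethoxy)benzaldehyde | O=Cc1ccc(OCOC)cc1OCOC | intermediate
26 | hepta-MOM (E)-chalcone carbinol (23 with the acetyl group condensed to the (2E)-3-[2,4-bis(methoxymethoxy)phenyl]prop-2-enoyl group), both carbinol epimers | OC(c1ccc(OCOC)c(CC=C(C)C)c1OCOC)[C@H]1[C@@H](c2c(OCOC)ccc(C(=O)/C=C/c3ccc(OCOC)cc3OCOC)c2OCOC)C=C(C)C[C@@H]1c1ccc(OCOC)cc1 | intermediate
27 | {(1R,2S,6S)-2-[3-[(2E)-3-[2,4-bis(methoxymethoxy)phenyl]prop-2-enoyl]-2,6-bis(methoxymethoxy)phenyl]-6-[4-(methoxymethoxy)phenyl]-4-methylcyclohex-3-en-1-yl}[2,4-bis(methoxymethoxy)-3-(3-methylbut-2-en-1-yl)phenyl]methanone | O=C(c1ccc(OCOC)c(CC=C(C)C)c1OCOC)[C@H]1[C@@H](c2c(OCOC)ccc(C(=O)/C=C/c3ccc(OCOC)cc3OCOC)c2OCOC)C=C(C)C[C@@H]1c1ccc(OCOC)cc1 | intermediate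
28 | {(1R,2S,6S)-2-[3-[(2E)-3-(2,4-dihydroxyphenyl)prop-2-enoyl]-2,6-dihydroxyphenyl]-6-(4-hydroxyphenyl)-4-methylcyclohex-3-en-1-yl}[2,4-dihydroxy-3-(3-methylbut-2-en-1-yl)phenyl]methanone (CNP0218862.2) | CC(C)=CCc1c(O)ccc(C(=O)[C@H]2[C@@H](c3c(O)ccc(C(=O)/C=C/c4ccc(O)cc4O)c3O)C=C(C)C[C@@H]2c2ccc(O)cc2)c1O | target

**Step count and risks**

Total step count: 17.
Longest linear sequence: 11 steps (steps 1, 2, 3, 4, 8, 9, 12, 13, 15, 16, 17; the branch through steps 5, 6, 7 counts 10).

Three steps most likely to fail: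

Step 8. The β-branched chiral aldehyde 12 may be mismatched with the (S)-amine, and the 2,6-dioxygenated, brominated carbinol is hindered, so rate or diastereoselectivity could fall. The fallback sets out from 12 and 5 and comes back at 13, replacing the catalytic allylation by an Ireland–Claisen rearrangement. Pinnick oxidation of 12 (NaClO2, NaH2PO4, 2-methylbut-2-ene, t-BuOH/H2O) gives (3S)-3-[4-(methoxymethoxy)phenyl]-5-methylhex-5-enoic acid F1. Horner–Wadsworth–Emmons olefination of 5 (triethyl phosphonoacetate, NaH, THF) gives ethyl (2E)-3-[3-bromo-2,6-bis(methoxymethoxy)phenyl]prop-2-enoate F2, and i-Bu2AlH (CH2Cl2, −78 °C) reduces it to (2E)-3-[3-bromo-2,6-bis(methoxymethoxy)phenyl]prop-2-en-1-ol F3. Esterification of the acid with this alcohol (EDC, DMAP, CH2Cl2) gives the cinnamyl ester F4. LiN(i-Pr)2 in THF/DMPU with Me3SiCl at −78 °C gives the (Z)-silyl ketene acetal F5, which rearranges through a chair on warming to the trimethylsilyl ester F6; aqueous work-up gives the syn acid F7. The (E)-alkene with the (Z)-ketene acetal gives the C1/C2 relationship of 13; the C6 centre is the only control over the enolate face, so the unwanted syn diastereomer is removed by chromatography at this stage. LiAlH4 (THF, 0 °C) gives the primary alcohol F8, and Dess–Martin oxidation returns 13.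

Step 12. The aryllithium may enolise the hindered aldehyde (epimerising C1) or exchange with the ring bromide of 14. The fallback sets out from 19 and comes back at 21. Quenching aryllithium 20 with I2 gives 1-iodo-2,4-bis(methoxymethoxy)-3-(3-methylbut-2-en-1-yl)benzene F9. This iodide is coupled with 14 by a Nozaki–Hiyama–Kishi reaction (CrCl2 4 equiv, NiCl2 2 mol%, DMF, 25 °C) to give 21; the arylchromium reagent is non-basic and selects the aldehyde and the C–I bond over the C–Br bond of 14.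

Step 17. Seven MOM ethers must be cleaved by acid next to a prenyl group ortho to phenols (chroman formation), a 2'-hydroxychalcone (flavanone formation) and an epimerisable ketone. The fallback sets out from 27 and comes back at 28. Me3SiOTf with 2,2'-bipyridyl (CH2Cl2, 0 °C) exchanges the aryl MOM ethers for silyl ethers without Brønsted acid, giving the heptakis(trimethylsilyl) ether F10. Neutral hydrolysis (H2O/THF) then frees the phenols to give 28.

**Further compounds**

F1 | step 8 | (3S)-3-[4-(methoxymethoxy)phenyl]-5-methylhex-5-enoic acid | C=C(C)C[C@@H](CC(=O)O)c1ccc(OCOC)cc1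
F2 | step 8 | ethyl (2E)-3-[3-bromo-2,6-bis(methoxymethoxy)phenyl]prop-2-enoate | CCOC(=O)/C=C/c1c(OCOC)ccc(Br)c1OCOC
F3 | step 8 | (2E)-3-[3-bromo-2,6-bis(methoxymethoxy)phenyl]prop-2-en-1-ol | OC/C=C/c1c(OCOC)ccc(Br)c1OCOC
F4 | step 8 | (2E)-3-[3-bromo-2,6-bis(methoxymethoxy)phenyl]prop-2-en-1-yl (3S)-3-[4-(methoxymethoxy)phenyl]-5-methylhex-5-enoate | C=C(C)C[C@@H](CC(=O)OC/C=C/c1c(OCOC)ccc(Br)c1OCOC)c1ccc(OCOC)cc1
F5 | step 8 | (Z)-O-trimethylsilyl ketene acetal of F4 | C=C(C)C[C@@H](/C=C(\O[Si](C)(C)C)OC/C=C/c1c(OCOC)ccc(Br)c1OCOC)c1ccc(OCOC)cc1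
F6 | step 8 | trimethylsilyl (2R,3S)-3-[3-bromo-2,6-bis(methoxymethoxy)phenyl]-2-{(1S)-1-[4-(methoxymethoxy)phenyl]-3-methylbut-3-en-1-yl}pent-4-enoate | C[Si](C)(C)OC(=O)[C@@H]([C@@H](c1c(OCOC)ccc(Br)c1OCOC)C=C)[C@H](CC(C)=C)c1ccc(OCOC)cc1
F7 | step 8 | (2R,3S)-3-[3-bromo-2,6-bis(methoxymethoxy)phenyl]-2-{(1S)-1-[4-(methoxymethoxy)phenyl]-3-methylbut-3-en-1-yl}pent-4-enoic acid | OC(=O)[C@@H]([C@@H](c1c(OCOC)ccc(Br)c1OCOC)C=C)[C@H](CC(C)=C)c1ccc(OCOC)cc1
F8 | step 8 | (2R,3S)-3-[3-bromo-2,6-bis(methoxymethoxy)phenyl]-2-{(1S)-1-[4-(methoxymethoxy)phenyl]-3-methylbut-3-en-1-yl}pent-4-en-1-ol | OC[C@@H]([C@@H](c1c(OCOC)ccc(Br)c1OCOC)C=C)[C@H](CC(C)=C)c1ccc(OCOC)cc1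
F9 | step 12 | 1-iodo-2,4-bis(methoxymethoxy)-3-(3-methylbut-2-en-1-yl)benzene | CC(C)=CCc1c(OCOC)ccc(I)c1OCOC
F10 | step 17 | heptakis(trimethylsilyl) ether of 28 | CC(C)=CCc1c(O[Si](C)(C)C)ccc(C(=O)[C@H]2[C@@H](c3c(O[Si](C)(C)C)ccc(C(=O)/C=C/c4ccc(O[Si](C)(C)C)cc4O[Si](C)(C)C)c3O[Si](C)(C)C)C=C(C)C[C@@H]2c2ccc(O[Si](C)(C)C)cc2)c1O[Si](C)(C)C
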